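**Plan**

- Retrosynthesis (chromone numbering O1, C2, C3, C4, C4a; the oxepine adds a CH2 and the O-bearing stereocentre): O1–C2 of the pyranone is cut first, which leaves an o-hydroxyaryl 1,3-diketone. C4a–C4 and C4–C3 are then cut together, so C4 becomes carbon monoxide, the A ring an aryl iodide, and the B ring with the oxepine a 1-benzoxepin-5-one. That ketone is cut at aryl–C(=O) and at the aryl ether O–CH bond.
- Enabling feature: C4 is a lone carbonyl carbon between the fully substituted A-ring carbon C4a and C3. C3 is the only α-CH2 of the benzoxepinone, because its other α-atom is the B-ring carbon C1'. The stereocentre lies γ to that carbonyl and cannot epimerise.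
- Forward order: the oxepine ring closes first (Parham cyclisation). The two halves are then joined through CO without ring formation. The pyranone closes last, under the acid that also removes MOM and TES. The A-ring iodide is made from phloroglucinol by three directed lithiations.
- Stereochemistry: the single stereocentre (R) comes from a Shi epoxidation of a Me2C=CH alkene to the (S)-epoxide, followed by SN2 inversion by a bromophenoxide. Nothing later touches it.

Key step: step 12

Assumption: the L-series Shi ketone (enantiomer of the D-fructose-derived catalyst, accessible from L-sorbose) is taken to give the (S)-epoxide from this R–CH=CMe2 alkene, as the spiro transition-state model predicts; if the sense proved opposite, the D-fructose-derived ketone would be used.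

**Step 1**
Reactants: 1 phloroglucinol (benzene-1,3,5-triol)
Product: 2 1,3,5-tris(methoxymethoxy)benzene
Conditions: MOMCl, i-Pr2NEt, CH2Cl2/DMF, 0 °C → rt
Reagents that add atoms: chloromethyl methyl ether (MOMCl), COCCl
Why: exhaustive O-alkylation of the three equivalent phenols with the reactive α-chloro ether under amine base (MOM ether formation, Williamson type) should give the tris-acetal that later directs every lithiation.

**Step 2**
Reactants: 2 1,3,5-tris(methoxymethoxy)benzene; 3 prenyl bromide (1-bromo-3-methylbut-2-ene)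
Product: 5 1,3,5-tris(methoxymethoxy)-2-(3-methylbut-2-en-1-yl)benzene, via 2-lithio-1,3,5-tris(methoxymethoxy)benzene 4 (not isolated)
Conditions: n-BuLi, THF, 0 °C → rt; CuBr·SMe2 (10 mol %), 3, −78 °C → rt
Reagents that add atoms: none
Why: directed ortho-metalation at a ring C–H flanked by two MOM ethers (all three positions are equivalent), followed by copper-catalysed SN2 allylation of the aryllithium at the primary carbon of prenyl bromide.

**Step 3**
Reactants: 5 1,3,5-tris(methoxymethoxy)-2-(3-methylbut-2-en-1-yl)benzene; 3 prenyl bromide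
Product: 7 1,3,5-tris(methoxymethoxy)-2,4-bis(3-methylbut-2-en-1-yl)benzene, via 4-lithio-1,3,5-tris(methoxymethoxy)-2-(3-methylbut-2-en-1-yl)benzene 6 (not isolated)
Conditions: n-BuLi, THF, 0 °C → rt; CuBr·SMe2 (10 mol %), 3, −78 °C → rt
Reagents that add atoms: none
Why: a second directed ortho-metalation at one of the two equivalent ring positions still flanked by two chelating MOM ethers, which should be kinetically preferred over removal of a benzylic/allylic proton, followed by the same copper-catalysed allylation.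

**Step 4**
Reactants: 7 1,3,5-tris(methoxymethoxy)-2,4-bis(3-methylbut-2-en-1-yl)benzene
Product: 9 2-iodo-1,3,5-tris(methoxymethoxy)-4,6-bis(3-methylbut-2-en-1-yl)benzene, via 2-lithio-1,3,5-tris(methoxymethoxy)-4,6-bis(3-methylbut-2-en-1-yl)benzene 8 (not isolated)
Conditions: n-BuLi, THF, 0 °C; I2, −78 °C → rt
Reagents that add atoms: iodine, II
Why: directed ortho-metalation of the last ring C–H and iodinolysis of the aryllithium (lithiation–iodination) should place iodine between two MOM ethers.

**Step 5**
Reactants: 10 4-bromoresorcinol (4-bromobenzene-1,3-diol)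
Product: 11 2-bromo-5-(methoxymethoxy)phenol
Conditions: MOMCl (1.0 equiv), K2CO3, acetone, 0 °C → rt
Reagents that add atoms: chloromethyl methyl ether (MOMCl), COCCl
Why: Williamson mono-etherification with one equivalent of MOMCl is expected to go mainly to the oxygen para to bromine, which is less hindered and, as the less acidic phenol, the more nucleophilic phenoxide; the regioisomer and the bis-ether would be removed by chromatography.

**Step 6**
Reactants: 12 2-methylbut-3-en-2-ol; 13 triethyl orthoacetate (1,1,1-triethoxyethane)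
Product: 15 ethyl 5-methylhex-4-enoate, via 1-ethoxy-1-[(2-methylbut-3-en-2-yl)oxy]ethene 14 (not isolated)
Conditions: 13 (excess, neat), EtCO2H (cat.), 140 °C, EtOH distilled off
Reagents that add atoms: none
Why: Johnson–Claisen orthoester rearrangement, in which the tertiary allylic alcohol exchanges into the orthoester, loses ethanol to the ketene acetal and undergoes a [3,3]-sigmatropic shift to the γ,δ-unsaturated ester with the Me2C=CH alkene.

**Step 7**
Reactants: 15 ethyl 5-methylhex-4-enoate
Product: 16 N-methoxy-N,5-dimethylhex-4-enamide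
Conditions: MeNHOMe·HCl, i-PrMgCl, THF, −20 → 0 °C
Reagents that add atoms: N,O-dimethylhydroxylamine hydrochloride, CNOC.Cl
Why: Weinreb amide formation by aminolysis of the ester with the chloromagnesium amide of N,O-dimethylhydroxylamine made in situ.

**Step 8**
Reactants: 16 N-methoxy-N,5-dimethylhex-4-enamide
Product: 17 3-[(2S)-3,3-dimethyloxiran-2-yl]-N-methoxy-N-methylpropanamide
Conditions: L-series Shi ketone (1,2:4,5-di-O-isopropylidene-β-L-erythro-2,3-hexodiulo-2,6-pyranose, 30 mol %), Oxone, K2CO3, Bu4NHSO4, Na2B4O7/Na2EDTA buffer, MeCN/DMM, 0 °C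
Reagents that add atoms: Oxone (potassium peroxymonosulfate), [K+].[O-]S(=O)(=O)OO
Why: Shi asymmetric epoxidation, in which the chiral dioxirane transfers oxygen to one face of the electron-rich trisubstituted alkene through a spiro transition state, so the catalyst enantiomer should fix the CH carbon of the epoxide as S while the amide stays inert.

**Step 9**
Reactants: 17 3-[(2S)-3,3-dimethyloxiran-2-yl]-N-methoxy-N-methylpropanamide; 11 2-bromo-5-(methoxymethoxy)phenol
Product: 18 (4R)-4-[2-bromo-5-(methoxymethoxy)phenoxy]-5-hydroxy-N-methoxy-N,5-dimethylhexanamide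
Conditions: 11 (1.3 equiv), Cs2CO3 (0.5 equiv), DMF, 90 °C
Reagents that add atoms: none
Why: base-mediated SN2 opening of the epoxide by the phenoxide at the less substituted (secondary) carbon with inversion should turn the (S)-epoxide carbon into the (R)-aryl ether stereocentre of the target and free the tertiary alcohol, the tertiary carbon not being attacked in the absence of acid.

**Step 10**
Reactants: 18 (4R)-4-[2-bromo-5-(methoxymethoxy)phenoxy]-5-hydroxy-N-methoxy-N,5-dimethylhexanamide
Product: 19 (4R)-4-[2-bromo-5-(methoxymethoxy)phenoxy]-N-methoxy-N,5-dimethyl-5-(triethylsilyloxy)hexanamide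
Conditions: TESOTf, 2,6-lutidine, CH2Cl2, −78 → 0 °C
Reagents that add atoms: triethylsilyl trifluoromethanesulfonate (TESOTf), CC[Si](CC)(CC)OS(=O)(=O)C(F)(F)F
Why: silylation of the hindered tertiary alcohol with the silyl triflate and 2,6-lutidine at low temperature, under which aryl MOM ethers persist, masks the hydroxyl for the organolithium and enolate chemistry that follow.

**Step 11**
Reactants: 19 (4R)-4-[2-bromo-5-(methoxymethoxy)phenoxy]-N-methoxy-N,5-dimethyl-5-(triethylsilyloxy)hexanamide
Product: 22 (2R)-8-(methoxymethoxy)-2-[2-(triethylsilyloxy)propan-2-yl]-3,4-dihydro-1-benzoxepin-5(2H)-one, via aryllithium from bromine–lithium exchange 20 (not isolated), via chelated lithium hemiaminal alkoxide 21 (not isolated)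
Conditions: t-BuLi (2.1 equiv), THF (dilute), −78 → −40 °C; aq NH4Cl
Reagents that add atoms: none
Why: Parham cyclisation, in which bromine–lithium exchange outruns attack of t-BuLi on the amide, the aryllithium adds 7-exo-trig to the Weinreb carbonyl, and the chelated tetrahedral intermediate prevents over-addition and collapses to the ketone on work-up, the stereocentre being remote and untouched.

**Step 12**
Reactants: 22 (2R)-8-(methoxymethoxy)-2-[2-(triethylsilyloxy)propan-2-yl]-3,4-dihydro-1-benzoxepin-5(2H)-one; 9 2-iodo-1,3,5-tris(methoxymethoxy)-4,6-bis(3-methylbut-2-en-1-yl)benzene; 23 carbon monoxide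
Product: 25 (2R)-8-(methoxymethoxy)-4-[2,4,6-tris(methoxymethoxy)-3,5-bis(3-methylbut-2-en-1-yl)benzoyl]-2-[2-(triethylsilyloxy)propan-2-yl]-3,4-dihydro-1-benzoxepin-5(2H)-one (C4 epimers in equilibrium through the enol), via sodium enolate of the benzoxepinone 24 (not isolated)
Conditions: NaHMDS (2.2 equiv), THF, 0 °C; then 9 (1.2 equiv), Pd(dba)2 (5 mol %), Xantphos (5 mol %), CO (1 atm), dioxane, 80 °C; aq NH4Cl
Reagents that add atoms: none
Why: Pd(0) inserts into the C–I bond of 9, CO undergoes migratory insertion to the aroyl-palladium (C4a–C4), the sodium enolate 24 replaces iodide on palladium and reductive elimination from the C-bound enolate forms C4–C3, after which the second equivalent of base removes the diketone from the cycle as its enolate. The closest known reaction type is the palladium-catalysed carbonylative α-arylation of aryl alkyl ketones with aryl iodides to give 1,3-diketones. No ring is closed in this step, so no mode of closure applies. The only new stereocentre, the diketone α-carbon, is not controlled and need not be, since it is enolisable and becomes sp2 in step 13, while the ring stereocentre is γ to the carbonyl and is not touched. The step needs carbonylative C-acylation to win over direct α-arylation and O-acylation and needs a single enolate regiochemistry: the two MOM ethers flanking the iodide slow direct C–C reductive elimination and favour CO insertion, the wide-bite-angle bisphosphine under CO supports the aroyl path, and the ketone can enolise only toward its one α-CH2 because its other flank is the arene. The prenyl alkenes sit meta to the iodide and cannot reach palladium for a Heck-type closure.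

**Step 13**
Reactants: 25 (2R)-8-(methoxymethoxy)-4-[2,4,6-tris(methoxymethoxy)-3,5-bis(3-methylbut-2-en-1-yl)benzoyl]-2-[2-(triethylsilyloxy)propan-2-yl]-3,4-dihydro-1-benzoxepin-5(2H)-one
Product: 27 target CNP0328977.2 (oxepine-bridged 5,7,4'-trihydroxy-6,8-diprenylflavone; R at the carbinol-bearing ring carbon), via fully deprotected 1,3-diketone 26 (not isolated)
Conditions: HCl (1.25 M in MeOH), 40 °C
Reagents that add atoms: none
Why: acid-catalysed methanolysis of the four MOM acetals and the TES ether is followed by cyclodehydration of the o-hydroxyaryl 1,3-diketone (the ring-closing stage of a Baker–Venkataraman flavone synthesis), in which either of the two equivalent ortho hydroxyls adds to the B-ring ketone and water is lost to form O1–C2 and the pyranone without touching the γ stereocentre.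

**Compound list**

1 | phloroglucinol (benzene-1,3,5-triol) | Oc1cc(O)cc(O)c1 | starting material
2 | 1,3,5-tris(methoxymethoxy)benzene | COCOc1cc(OCOC)cc(OCOC)c1 | intermediate
3 | prenyl bromide (1-bromo-3-methylbut-2-ene) | CC(C)=CCBr | starting material
4 | 2-lithio-1,3,5-tris(methoxymethoxy)benzene | [Li]c1c(OCOC)cc(OCOC)cc1OCOC | intermediate
5 | 1,3,5-tris(methoxymethoxy)-2-(3-methylbut-2-en-1-yl)benzene | COCOc1cc(OCOC)c(CC=C(C)C)c(OCOC)c1 | intermediate
6 | 4-lithio-1,3,5-tris(methoxymethoxy)-2-(3-methylbut-2-en-1-yl)benzene | COCOc1cc(OCOC)c([Li])c(OCOC)c1CC=C(C)C | intermediate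
7 | 1,3,5-tris(methoxymethoxy)-2,4-bis(3-methylbut-2-en-1-yl)benzene | COCOc1cc(OCOC)c(CC=C(C)C)c(OCOC)c1CC=C(C)C | intermediate
8 | 2-lithio-1,3,5-tris(methoxymethoxy)-4,6-bis(3-methylbut-2-en-1-yl)benzene | COCOc1c([Li])c(OCOC)c(CC=C(C)C)c(OCOC)c1CC=C(C)C | intermediate
9 | 2-iodo-1,3,5-tris(methoxymethoxy)-4,6-bis(3-methylbut-2-en-1-yl)benzene | COCOc1c(I)c(OCOC)c(CC=C(C)C)c(OCOC)c1CC=C(C)C | intermediate
10 | 4-bromoresorcinol (4-bromobenzene-1,3-diol) | Oc1ccc(Br)c(O)c1 | starting material
11 | 2-bromo-5-(methoxymethoxy)phenol | COCOc1ccc(Br)c(O)c1 | intermediate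
12 | 2-methylbut-3-en-2-ol | CC(C)(O)C=C | starting material
13 | triethyl orthoacetate (1,1,1-triethoxyethane) | CCOC(C)(OCC)OCC | starting material
14 | 1-ethoxy-1-[(2-methylbut-3-en-2-yl)oxy]ethene | C=C(OCC)OC(C)(C)C=C | intermediate
15 | ethyl 5-methylhex-4-enoate | CCOC(=O)CCC=C(C)C | intermediate
16 | N-methoxy-N,5-dimethylhex-4-enamide | CON(C)C(=O)CCC=C(C)C | intermediate
17 | 3-[(2S)-3,3-dimethyloxiran-2-yl]-N-methoxy-N-methylpropanamide | CON(C)C(=O)CC[C@@H]1OC1(C)C | intermediate
18 | (4R)-4-[2-bromo-5-(methoxymethoxy)phenoxy]-5-hydroxy-N-methoxy-N,5-dimethylhexanamide | CON(C)C(=O)CC[C@H](C(C)(C)O)Oc1cc(OCOC)ccc1Br | intermediate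
19 | (4R)-4-[2-bromo-5-(methoxymethoxy)phenoxy]-N-methoxy-N,5-dimethyl-5-(triethylsilyloxy)hexanamide | CON(C)C(=O)CC[C@H](C(C)(C)O[Si](CC)(CC)CC)Oc1cc(OCOC)ccc1Br | intermediate
20 | (4R)-4-[2-lithio-5-(methoxymethoxy)phenoxy]-N-methoxy-N,5-dimethyl-5-(triethylsilyloxy)hexanamide | CON(C)C(=O)CC[C@H](C(C)(C)O[Si](CC)(CC)CC)Oc1cc(OCOC)ccc1[Li] | intermediate
21 | lithium (2R)-5-[methoxy(methyl)amino]-8-(methoxymethoxy)-2-[2-(triethylsilyloxy)propan-2-yl]-2,3,4,5-tetrahydro-1-benzoxepin-5-olate (C5 epimers) | [Li]OC1(N(C)OC)CC[C@H](C(C)(C)O[Si](CC)(CC)CC)Oc2cc(OCOC)ccc21 | intermediate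
22 | (2R)-8-(methoxymethoxy)-2-[2-(triethylsilyloxy)propan-2-yl]-3,4-dihydro-1-benzoxepin-5(2H)-one | O=C1CC[C@H](C(C)(C)O[Si](CC)(CC)CC)Oc2cc(OCOC)ccc21 | intermediate
23 | carbon monoxide | [C-]#[O+] | starting material
24 | sodium (2R)-8-(methoxymethoxy)-2-[2-(triethylsilyloxy)propan-2-yl]-2,3-dihydro-1-benzoxepin-5-olate | [Na+].[O-]C1=CC[C@H](C(C)(C)O[Si](CC)(CC)CC)Oc2cc(OCOC)ccc12 | intermediate
25 | (2R)-8-(methoxymethoxy)-4-[2,4,6-tris(methoxymethoxy)-3,5-bis(3-methylbut-2-en-1-yl)benzoyl]-2-[2-(triethylsilyloxy)propan-2-yl]-3,4-dihydro-1-benzoxepin-5(2H)-one (C4 epimers, enol) | COCOc1c(C(=O)C2C[C@H](C(C)(C)O[Si](CC)(CC)CC)Oc3cc(OCOC)ccc3C2=O)c(OCOC)c(CC=C(C)C)c(OCOC)c1CC=C(C)C | intermediate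
26 | (2R)-8-hydroxy-2-(2-hydroxypropan-2-yl)-4-[2,4,6-trihydroxy-3,5-bis(3-methylbut-2-en-1-yl)benzoyl]-3,4-dihydro-1-benzoxepin-5(2H)-one (C4 epimers, enol) | Oc1c(C(=O)C2C[C@H](C(C)(C)O)Oc3cc(O)ccc3C2=O)c(O)c(CC=C(C)C)c(O)c1CC=C(C)C | intermediate
27 | CNP0328977.2: 5,7,4'-trihydroxy-6,8-bis(3-methylbut-2-en-1-yl)flavone whose C3 is joined through CH2–CH[C(CH3)2OH]–O to C2' (oxepine ring, R at the CH) | CC(C)=CCc1c(O)c(CC=C(C)C)c2oc3c(c(=O)c2c1O)C[C@H](C(C)(C)O)Oc1cc(O)ccc1-3 | target

**Step count**

Total: 13 steps. Longest linear sequence: 8 steps (steps 6, 7, 8, 9, 10, 11, 12, 13, from 2-methylbut-3-en-2-ol and triethyl orthoacetate).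

**Steps most likely to fail**

Step 12. The crowded aroyl-palladium may be captured too slowly by the enolate, so that reduction of the iodide, direct arylation or O-acylation takes over. The fallback sets out from 7 and 22 and rejoins at 25, and makes the same two bonds in two polar steps. Lithiation of 7 as in step 4 gives 8, which is quenched with DMF to give 2,4,6-tris(methoxymethoxy)-3,5-bis(3-methylbut-2-en-1-yl)benzaldehyde F1. The sodium enolate 24 (from 22, NaHMDS, THF, −78 °C) adds to F1 in an aldol reaction to give the β-hydroxy ketone (2R)-4-{hydroxy[2,4,6-tris(methoxymethoxy)-3,5-bis(3-methylbut-2-en-1-yl)phenyl]methyl}-8-(methoxymethoxy)-2-[2-(triethylsilyloxy)propan-2-yl]-3,4-dihydro-1-benzoxepin-5(2H)-one F2. Dess–Martin periodinane (NaHCO3, CH2Cl2) then oxidises F2 to diketone 25.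

Step 9. Intermolecular SN2 attack at the secondary epoxide carbon next to the quaternary centre may be sluggish, and at the temperature required the epoxide may be lost by elimination, or the freed tertiary alkoxide may lactonise onto the amide. The fallback sets out from 11 and 17 and rejoins at 22; it makes the opening intramolecular and closes the oxepine through the C–O bond instead of the C–C bond.
- Benzylation of 11 (BnBr, K2CO3, DMF) gives 1-(benzyloxy)-2-bromo-5-(methoxymethoxy)benzene F3.
- Bromine–lithium exchange (n-BuLi, THF, −78 °C) gives [2-(benzyloxy)-4-(methoxymethoxy)phenyl]lithium F4.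
- F4 adds to the Weinreb amide 17 to give 1-[2-(benzyloxy)-4-(methoxymethoxy)phenyl]-3-[(2S)-3,3-dimethyloxiran-2-yl]propan-1-one F5.
- Hydrogenolysis (H2, Pd/C, EtOAc) frees 3-[(2S)-3,3-dimethyloxiran-2-yl]-1-[2-hydroxy-4-(methoxymethoxy)phenyl]propan-1-one F6.
- K2CO3 in DMF at 60 °C lets the phenoxide open the epoxide 7-exo-tet at the secondary carbon with inversion, giving (2R)-2-(2-hydroxypropan-2-yl)-8-(methoxymethoxy)-3,4-dihydro-1-benzoxepin-5(2H)-one F7.
- Silylation as in step 10 gives 22.

Step 11. The aryllithium may be quenched by proton transfer, or its seven-membered closure may be slow enough for t-BuLi to attack the amide. The fallback sets out from 19 and rejoins at 22, and forms the aryl–carbon bond by palladium instead of lithium.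
- DIBAL-H (THF, −78 °C) reduces 19 to (4R)-4-[2-bromo-5-(methoxymethoxy)phenoxy]-5-methyl-5-(triethylsilyloxy)hexanal F8.
- Wittig methylenation (Ph3P=CH2, THF) gives 1-bromo-4-(methoxymethoxy)-2-{[(3R)-2-methyl-2-(triethylsilyloxy)hept-6-en-3-yl]oxy}benzene F9.
- A 7-exo intramolecular Heck reaction (Pd(OAc)2, PPh3, Ag2CO3, MeCN, 80 °C) gives (2R)-8-(methoxymethoxy)-5-methylidene-2-[2-(triethylsilyloxy)propan-2-yl]-2,3,4,5-tetrahydro-1-benzoxepine F10.
- Lemieux–Johnson cleavage (OsO4 cat., NaIO4, 2,6-lutidine, dioxane/H2O) of the exocyclic alkene gives ketone 22.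

**Further compounds**

F1 | step 12 | 2,4,6-tris(methoxymethoxy)-3,5-bis(3-methylbut-2-en-1-yl)benzaldehyde | COCOc1c(C=O)c(OCOC)c(CC=C(C)C)c(OCOC)c1CC=C(C)C
F2 | step 12 | (2R)-4-{hydroxy[2,4,6-tris(methoxymethoxy)-3,5-bis(3-methylbut-2-en-1-yl)phenyl]methyl}-8-(methoxymethoxy)-2-[2-(triethylsilyloxy)propan-2-yl]-3,4-dihydro-1-benzoxepin-5(2H)-one (diastereomers at the two new centres) | COCOc1c(C(O)C2C[C@H](C(C)(C)O[Si](CC)(CC)CC)Oc3cc(OCOC)ccc3C2=O)c(OCOC)c(CC=C(C)C)c(OCOC)c1CC=C(C)C
F3 | step 9 | 1-(benzyloxy)-2-bromo-5-(methoxymethoxy)benzene | COCOc1ccc(Br)c(OCc2ccccc2)c1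
F4 | step 9 | [2-(benzyloxy)-4-(methoxymethoxy)phenyl]lithium | [Li]c1ccc(OCOC)cc1OCc1ccccc1
F5 | step 9 | 1-[2-(benzyloxy)-4-(methoxymethoxy)phenyl]-3-[(2S)-3,3-dimethyloxiran-2-yl]propan-1-one | COCOc1ccc(C(=O)CC[C@@H]2OC2(C)C)c(OCc2ccccc2)c1
F6 | step 9 | 3-[(2S)-3,3-dimethyloxiran-2-yl]-1-[2-hydroxy-4-(methoxymethoxy)phenyl]propan-1-one | COCOc1ccc(C(=O)CC[C@@H]2OC2(C)C)c(O)c1
F7 | step 9 | (2R)-2-(2-hydroxypropan-2-yl)-8-(methoxymethoxy)-3,4-dihydro-1-benzoxepin-5(2H)-one | O=C1CC[C@H](C(C)(C)O)Oc2cc(OCOC)ccc21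
F8 | step 11 | (4R)-4-[2-bromo-5-(methoxymethoxy)phenoxy]-5-methyl-5-(triethylsilyloxy)hexanal | O=CCC[C@H](C(C)(C)O[Si](CC)(CC)CC)Oc1cc(OCOC)ccc1Br
F9 | step 11 | 1-bromo-4-(methoxymethoxy)-2-{[(3R)-2-methyl-2-(triethylsilyloxy)hept-6-en-3-yl]oxy}benzene | C=CCC[C@H](C(C)(C)O[Si](CC)(CC)CC)Oc1cc(OCOC)ccc1Br
F10 | step 11 | (2R)-8-(methoxymethoxy)-5-methylidene-2-[2-(triethylsilyloxy)propan-2-yl]-2,3,4,5-tetrahydro-1-benzoxepine | C=C1CC[C@H](C(C)(C)O[Si](CC)(CC)CC)Oc2cc(OCOC)ccc21
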